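**Assumption:** germacranolide numbering is used for the target's carbons (C6 lactone carbinol, C7 ring-fusion carbon, C8 ester carbinol, C10 tertiary carbinol, C11–C13 the methylene-lactone carbons). The SMILES encodes 6S,7R,8R,10R,2′S, a cis-fused lactone, a 1E and a 4Z alkene.

## Retrosynthetic overview

1. Target ⇐ oxidation of the C3 carbinol ⇐ Nozaki–Hiyama–Kishi closure of the ten-membered ring (C3–C4) from an (E)-enal and a (Z)-vinyl iodide; the enal comes from cross-metathesis.
2. cis-α-Methylene-γ-butyrolactone (C6–C7 bond) ⇐ chiral Brønsted-acid-catalysed allylboration/lactonisation of (Z)-3-iodobut-2-enal with a 2-(methoxycarbonyl)allylboronate that carries C8–C10.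
3. Allylboronate ⇐ (Z)-α-bromo enoate (Wittig) + borylmethylzinc (Negishi) ⇐ α-acyloxy aldehyde.
4. C8 ⇐ L-proline aldol of acetone with 2,2-dimethoxyacetaldehyde; C10 ⇐ chelation-controlled vinyl Grignard addition; (S)-2-methylbutanoate ⇐ asymmetric hydrogenation of tiglic acid.
5. Ring order: the lactone ring is formed first (step 10), the ten-membered carbocycle second (step 12).

## Route

Step 1
Reactants: 1 tiglic acid
Product: 2 (S)-2-methylbutanoic acid
Conditions: Ru(OAc)2[(S)-H8-BINAP] (0.5 mol%), H2 (2 atm), MeOH, 20 °C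
Reagents that add atoms: none
Why: Asymmetric hydrogenation of an α,β-unsaturated carboxylic acid on a carboxylate-bound divalent ruthenium–biaryl diphosphine catalyst, the (S)-ligand delivering hydrogen to the face that gives the (S)-acid (about 97% ee expected).

Step 2
Reactants: 3 but-2-yn-1-ol
Product: 5 (Z)-3-iodobut-2-en-1-ol, via cyclic alkenylalanate 4 (not isolated)
Conditions: NaAlH2(OCH2CH2OMe)2 (1.4 equiv), THF, 0 °C → rt; then I2, −78 → 0 °C
Reagents that add atoms: iodine, II
Why: Hydroxyl-directed trans-hydroalumination puts aluminium on C3 cis to the carbinol carbon (five-membered alanate), and iodinolysis with retention gives the (Z)-vinyl iodide.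

Step 3
Reactants: 5 (Z)-3-iodobut-2-en-1-ol
Product: 6 (Z)-3-iodobut-2-enal
Conditions: MnO2 (15 equiv), CH2Cl2, rt, dark; used at once
Reagents that add atoms: none
Why: Manganese dioxide oxidation is selective for the allylic alcohol and mild enough to keep the Z geometry of the β-iodo enal.

Step 4
Reactants: 7 acetone; 8 2,2-dimethoxyacetaldehyde
Product: 9 (4R)-4-hydroxy-5,5-dimethoxypentan-2-one
Conditions: L-proline (20 mol%), acetone as solvent, 4 °C, 48 h
Reagents that add atoms: none
Why: Proline-catalysed direct aldol reaction (enamine catalysis) in which the acetone enamine, oriented by the carboxylic acid hydrogen bond, attacks the Re face of the α-branched, α-oxygenated aldehyde and sets the (R)-carbinol that becomes C8.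

Step 5
Reactants: 9 (4R)-4-hydroxy-5,5-dimethoxypentan-2-one; 10 vinylmagnesium bromide
Product: 11 (2R,4R)-1,1-dimethoxy-4-methylhex-5-ene-2,4-diol
Conditions: 10 (3.0 equiv), CH2Cl2–THF, −78 °C
Reagents that add atoms: none
Why: Chelation-controlled Grignard addition in which the first equivalent forms the C8 magnesium alkoxide, whose six-membered chelate with the ketone exposes the carbonyl face anti to the C8 substituent, so vinyl adds to give the (4R) tertiary carbinol (C10), the minor C10 epimer being removed by chromatography.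

Step 6
Reactants: 11 (2R,4R)-1,1-dimethoxy-4-methylhex-5-ene-2,4-diol; 2 (S)-2-methylbutanoic acid
Product: 12 (2R,4R)-4-hydroxy-1,1-dimethoxy-4-methylhex-5-en-2-yl (2S)-2-methylbutanoate
Conditions: DCC (1.1 equiv), DMAP (0.1 equiv), CH2Cl2, 0 °C → rt
Reagents that add atoms: none
Why: Steglich esterification acylates the secondary C8 hydroxyl selectively over the tertiary C10 hydroxyl without touching any stereocentre.

Step 7
Reactants: 12 (2R,4R)-4-hydroxy-1,1-dimethoxy-4-methylhex-5-en-2-yl (2S)-2-methylbutanoate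
Product: 14 (2R,4R)-4-methyl-1-oxo-4-[(triethylsilyl)oxy]hex-5-en-2-yl (2S)-2-methylbutanoate, via collidinium salt 13 (not isolated)
Conditions: Et3SiOTf (3.0 equiv), 2,4,6-collidine (4.5 equiv), CH2Cl2, 0 °C; then H2O, rt
Reagents that add atoms: triethylsilyl trifluoromethanesulfonate, CC[Si](CC)(CC)OS(=O)(=O)C(F)(F)F; water, O
Why: Silyl triflate/collidine acetal cleavage converts the dimethyl acetal into an N-(α-methoxyalkyl)collidinium salt that water hydrolyses to the aldehyde without acid, while the same reagent silylates the tertiary C10 hydroxyl that would otherwise close a lactol onto the new aldehyde.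

Step 8
Reactants: 14 (2R,4R)-4-methyl-1-oxo-4-[(triethylsilyl)oxy]hex-5-en-2-yl (2S)-2-methylbutanoate; 15 methyl (triphenylphosphoranylidene)acetate
Product: 17 methyl (2Z,4R,6R)-2-bromo-6-methyl-4-{[(2S)-2-methylbutanoyl]oxy}-6-[(triethylsilyl)oxy]octa-2,7-dienoate, via bromo ylide 16 (not isolated)
Conditions: 15 (1.3 equiv), NBS (1.3 equiv), CH2Cl2, −20 °C, 1 h; then 14, 0 °C → rt
Reagents that add atoms: N-bromosuccinimide, O=C1CCC(=O)N1Br
Why: One-pot ylide bromination and Wittig olefination, in which the stabilised α-bromo ylide gives mainly the (Z)-α-bromo enoate (C8 chain trans to CO2Me), the geometry that is later transcribed into the cis ring fusion.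

Step 9
Reactants: 17 methyl (2Z,4R,6R)-2-bromo-6-methyl-4-{[(2S)-2-methylbutanoyl]oxy}-6-[(triethylsilyl)oxy]octa-2,7-dienoate; 18 2-(iodomethyl)-4,4,5,5-tetramethyl-1,3,2-dioxaborolane
Product: 20 methyl (2E,4R,6R)-6-methyl-4-{[(2S)-2-methylbutanoyl]oxy}-2-[(4,4,5,5-tetramethyl-1,3,2-dioxaborolan-2-yl)methyl]-6-[(triethylsilyl)oxy]octa-2,7-dienoate, via borylmethylzinc iodide 19 (not isolated)
Conditions: 18, activated zinc dust, THF, rt, 2 h, decant; then 17, Pd(PPh3)4 (5 mol%), THF, 40 °C
Reagents that add atoms: none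
Why: Negishi cross-coupling (zerovalent palladium) of the borylmethylzinc reagent with the activated alkenyl bromide proceeds with retention of alkene geometry and gives the 2-(methoxycarbonyl)allylboronate with the C8 chain cis to CH2Bpin.

Step 10
Reactants: 20 methyl (2E,4R,6R)-6-methyl-4-{[(2S)-2-methylbutanoyl]oxy}-2-[(4,4,5,5-tetramethyl-1,3,2-dioxaborolan-2-yl)methyl]-6-[(triethylsilyl)oxy]octa-2,7-dienoate; 6 (Z)-3-iodobut-2-enal
Product: 22 (1R,3R)-3-hydroxy-1-[(2R,3R)-2-[(1Z)-2-iodoprop-1-en-1-yl]-4-methylidene-5-oxooxolan-3-yl]-3-methylpent-4-en-1-yl (2S)-2-methylbutanoate, via borate ester 21 (not isolated)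
Conditions: 6 (1.5 equiv), (R)-3,3′-bis(2,4,6-triisopropylphenyl)-1,1′-binaphthyl-2,2′-diyl N-triflylphosphoramide (10 mol%), 4 Å MS, toluene, −20 °C → rt; then HF·pyridine, THF, 0 °C → rt
Reagents that add atoms: none
Why: Proposed new method: a chiral Brønsted-acid-catalysed, double-stereodifferentiating allylboration–lactonisation of a γ-substituted 2-(methoxycarbonyl)allyl pinacolboronate with a β-iodo enal, a reagent class so far activated only by achiral Lewis or Brønsted acids; the phosphoramide N–H protonates the pseudo-axial pinacol oxygen (raising boron Lewis acidity enough for this deactivated boronate) while P=O binds the formyl C–H, so the reaction runs through a closed chair (type-one allylboration) with the aldehyde substituent equatorial and the C8 chain, cis to CH2B, axial, which gives the 6,7-syn adduct and hence the cis-lactone; the (R)-catalyst is expected, by analogy with known allylborations, to direct attack to the Re face of the aldehyde (C6 as in the target), the same pairing that the C8 stereocentre favours (C8–H eclipsing the alkene to avoid A(1,3) strain, aldehyde approaching anti to the C9 chain), so C6 and C7 are set in a matched case; HF·pyridine then cleaves the borate and the silyl ether and the C6 hydroxyl lactonises onto the methyl ester; the closest known reactions are the chiral phosphoric acid-catalysed allylboration of aldehydes with simple allyl and crotyl pinacolboronates and the triflic acid- or Sc(OTf)3-catalysed allylboration with 2-alkoxycarbonyl allylboronates.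

Step 11
Reactants: 22 (1R,3R)-3-hydroxy-1-[(2R,3R)-2-[(1Z)-2-iodoprop-1-en-1-yl]-4-methylidene-5-oxooxolan-3-yl]-3-methylpent-4-en-1-yl (2S)-2-methylbutanoate; 23 (E)-but-2-enal
Product: 24 (1R,3R,4E)-3-hydroxy-1-[(2R,3R)-2-[(1Z)-2-iodoprop-1-en-1-yl]-4-methylidene-5-oxooxolan-3-yl]-3-methyl-6-oxohex-4-en-1-yl (2S)-2-methylbutanoate
Conditions: second-generation Hoveyda–Grubbs catalyst (5 mol%), 23 (5 equiv), CH2Cl2, 40 °C
Reagents that add atoms: none
Why: Olefin cross-metathesis in which only the monosubstituted vinyl group of the free tertiary allylic alcohol reacts (the 1,1-disubstituted acrylate and the trisubstituted vinyl iodide are inert) and exchange with crotonaldehyde gives the (E)-enal.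

Step 12
Reactants: 24 (1R,3R,4E)-3-hydroxy-1-[(2R,3R)-2-[(1Z)-2-iodoprop-1-en-1-yl]-4-methylidene-5-oxooxolan-3-yl]-3-methyl-6-oxohex-4-en-1-yl (2S)-2-methylbutanoate
Product: 25 (3aR,4R,6R,7E,10Z,11aS)-6,9-dihydroxy-6,10-dimethyl-3-methylidene-2-oxo-2,3,3a,4,5,6,9,11a-octahydrocyclodeca[b]furan-4-yl (2S)-2-methylbutanoate (mixture of C9 epimers)
Conditions: CrCl2 (10 equiv), NiCl2 (0.1 equiv), DMSO–THF (3:1), 2 mM, slow addition, rt
Reagents that add atoms: none
Why: Nozaki–Hiyama–Kishi macrocyclisation in which nickel-catalysed activation of the (Z)-vinyl iodide and transmetalation to trivalent chromium give an alkenylchromium that adds 1,2 to the enal under high dilution with retention of the Z geometry, closing the ten-membered ring at C3–C4 (the configuration of the new C3 carbinol is irrelevant).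

Step 13
Reactants: 25 (3aR,4R,6R,7E,10Z,11aS)-6,9-dihydroxy-6,10-dimethyl-3-methylidene-2-oxo-2,3,3a,4,5,6,9,11a-octahydrocyclodeca[b]furan-4-yl (2S)-2-methylbutanoate
Product: 26 (3aR,4R,6R,7E,10Z,11aS)-6-hydroxy-6,10-dimethyl-3-methylidene-2,9-dioxo-2,3,3a,4,5,6,9,11a-octahydrocyclodeca[b]furan-4-yl (2S)-2-methylbutanoate
Conditions: Dess–Martin periodinane (1.5 equiv), CH2Cl2, 0 °C → rt
Reagents that add atoms: none
Why: Dess–Martin oxidation converts the doubly allylic secondary alcohol into the cross-conjugated dienone, while the tertiary C10 alcohol cannot be oxidised and no stereocentre is affected.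

## Compound list

1 | tiglic acid [(2E)-2-methylbut-2-enoic acid] | C/C=C(\C)C(=O)O | starting material
2 | (S)-2-methylbutanoic acid | CC[C@H](C)C(=O)O | intermediate
3 | but-2-yn-1-ol | CC#CCO | starting material
4 | sodium cyclic (Z)-alkenylalanate (five-membered O–Al–C(CH3)=CH–CH2 ring, two 2-methoxyethoxy groups on aluminium) | [Na+].CC1=CCO[Al-]1(OCCOC)OCCOC | intermediate
5 | (Z)-3-iodobut-2-en-1-ol | OC/C=C(/C)I | intermediate
6 | (Z)-3-iodobut-2-enal | O=C/C=C(/C)I | intermediate
7 | acetone | CC(C)=O | starting material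
8 | 2,2-dimethoxyacetaldehyde | COC(OC)C=O | starting material
9 | (4R)-4-hydroxy-5,5-dimethoxypentan-2-one | CC(=O)C[C@@H](O)C(OC)OC | intermediate
10 | vinylmagnesium bromide | C=C[Mg]Br | starting material
11 | (2R,4R)-1,1-dimethoxy-4-methylhex-5-ene-2,4-diol | C=C[C@](C)(O)C[C@@H](O)C(OC)OC | intermediate
12 | (2R,4R)-4-hydroxy-1,1-dimethoxy-4-methylhex-5-en-2-yl (2S)-2-methylbutanoate | C=C[C@](C)(O)C[C@@H](OC(=O)[C@@H](C)CC)C(OC)OC | intermediate
13 | 1-[(2R,4R)-1-methoxy-4-methyl-2-{[(2S)-2-methylbutanoyl]oxy}-4-[(triethylsilyl)oxy]hex-5-en-1-yl]-2,4,6-trimethylpyridinium trifluoromethanesulfonate (C1 epimers) | C=C[C@](C)(O[Si](CC)(CC)CC)C[C@@H](OC(=O)[C@@H](C)CC)C(OC)[n+]1c(C)cc(C)cc1C.[O-]S(=O)(=O)C(F)(F)F | intermediate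
14 | (2R,4R)-4-methyl-1-oxo-4-[(triethylsilyl)oxy]hex-5-en-2-yl (2S)-2-methylbutanoate | C=C[C@](C)(O[Si](CC)(CC)CC)C[C@@H](OC(=O)[C@@H](C)CC)C=O | intermediate
15 | methyl (triphenylphosphoranylidene)acetate | COC(=O)C=P(c1ccccc1)(c1ccccc1)c1ccccc1 | starting material
16 | methyl bromo(triphenylphosphoranylidene)acetate | COC(=O)C(Br)=P(c1ccccc1)(c1ccccc1)c1ccccc1 | intermediate
17 | methyl (2Z,4R,6R)-2-bromo-6-methyl-4-{[(2S)-2-methylbutanoyl]oxy}-6-[(triethylsilyl)oxy]octa-2,7-dienoate | COC(=O)/C(Br)=C/[C@H](OC(=O)[C@@H](C)CC)C[C@@](C)(O[Si](CC)(CC)CC)C=C | intermediate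
18 | 2-(iodomethyl)-4,4,5,5-tetramethyl-1,3,2-dioxaborolane | CC1(C)OB(CI)OC1(C)C | starting material
19 | iodo[(4,4,5,5-tetramethyl-1,3,2-dioxaborolan-2-yl)methyl]zinc | CC1(C)OB(C[Zn]I)OC1(C)C | intermediate
20 | methyl (2E,4R,6R)-6-methyl-4-{[(2S)-2-methylbutanoyl]oxy}-2-[(4,4,5,5-tetramethyl-1,3,2-dioxaborolan-2-yl)methyl]-6-[(triethylsilyl)oxy]octa-2,7-dienoate | COC(=O)/C(CB1OC(C)(C)C(C)(C)O1)=C/[C@H](OC(=O)[C@@H](C)CC)C[C@@](C)(O[Si](CC)(CC)CC)C=C | intermediate
21 | methyl (3S,4R,5Z)-6-iodo-2-methylidene-3-[(1R,3R)-3-methyl-1-{[(2S)-2-methylbutanoyl]oxy}-3-[(triethylsilyl)oxy]pent-4-en-1-yl]-4-[(4,4,5,5-tetramethyl-1,3,2-dioxaborolan-2-yl)oxy]hept-5-enoate | COC(=O)C(=C)[C@@H]([C@@H](OB1OC(C)(C)C(C)(C)O1)/C=C(/C)I)[C@H](OC(=O)[C@@H](C)CC)C[C@@](C)(O[Si](CC)(CC)CC)C=C | intermediate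
22 | (1R,3R)-3-hydroxy-1-[(2R,3R)-2-[(1Z)-2-iodoprop-1-en-1-yl]-4-methylidene-5-oxooxolan-3-yl]-3-methylpent-4-en-1-yl (2S)-2-methylbutanoate (cis-lactone) | C=C1C(=O)O[C@@H](/C=C(/C)I)[C@H]1[C@H](OC(=O)[C@@H](C)CC)C[C@@](C)(O)C=C | intermediate
23 | (E)-but-2-enal (crotonaldehyde) | C/C=C/C=O | starting material
24 | (1R,3R,4E)-3-hydroxy-1-[(2R,3R)-2-[(1Z)-2-iodoprop-1-en-1-yl]-4-methylidene-5-oxooxolan-3-yl]-3-methyl-6-oxohex-4-en-1-yl (2S)-2-methylbutanoate | C=C1C(=O)O[C@@H](/C=C(/C)I)[C@H]1[C@H](OC(=O)[C@@H](C)CC)C[C@@](C)(O)/C=C/C=O | intermediate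
25 | (3aR,4R,6R,7E,10Z,11aS)-6,9-dihydroxy-6,10-dimethyl-3-methylidene-2-oxo-2,3,3a,4,5,6,9,11a-octahydrocyclodeca[b]furan-4-yl (2S)-2-methylbutanoate (C9 epimers) | C=C1C(=O)O[C@H]2/C=C(/C)C(O)/C=C/[C@](C)(O)C[C@@H](OC(=O)[C@@H](C)CC)[C@@H]12 | intermediate
26 | (3aR,4R,6R,7E,10Z,11aS)-6-hydroxy-6,10-dimethyl-3-methylidene-2,9-dioxo-2,3,3a,4,5,6,9,11a-octahydrocyclodeca[b]furan-4-yl (2S)-2-methylbutanoate (CNP0315499.4) | C=C1C(=O)O[C@H]2/C=C(/C)C(=O)/C=C/[C@](C)(O)C[C@@H](OC(=O)[C@@H](C)CC)[C@@H]12 | target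

## Step count and risks

Total steps: 13. Longest linear sequence: 10 (steps 4 to 13).

**Step 10 (the proposed allylboration).** The deactivated, γ-branched boronate may be too slow under chiral Brønsted acid catalysis, or the catalyst and the C8 centre may not reinforce each other. The fallback uses known chemistry, sets out from 17 and comes back at 22. Stille coupling of 17 with (tributylstannyl)methanol (Pd(PPh3)4, toluene, 80 °C) gives the allylic alcohol methyl (2E,4R,6R)-2-(hydroxymethyl)-6-methyl-4-{[(2S)-2-methylbutanoyl]oxy}-6-[(triethylsilyl)oxy]octa-2,7-dienoate F1. Appel bromination (CBr4, PPh3, CH2Cl2, 0 °C) gives the (Z)-2-(bromomethyl) enoate F2. An indium-mediated Barbier allylation of aldehyde 6 (indium powder, THF–H2O, rt) then runs through the same closed, syn-selective transition state under substrate control and gives the hydroxy ester F3; indium is chosen because it is least prone to 1,4-elimination of the allylic acyloxy group. HF·pyridine closes the lactone and removes the silyl group to give 22.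

**Step 12 (ten-membered ring closure).** Medium-ring strain may favour oligomers or reduction of the iodide. The fallback sets out from 22, replaces steps 11 to 13 and comes back at 26. Carbonylative Stille coupling of 22 with tributyl(vinyl)stannane under CO (Pd2(dba)3, AsPh3, copper iodide CuI, NMP, 50 °C) gives the cross-conjugated divinyl ketone (1R,3R)-3-hydroxy-3-methyl-1-[(2S,3R)-4-methylidene-2-[(1Z)-2-methyl-3-oxopenta-1,4-dien-1-yl]-5-oxooxolan-3-yl]pent-4-en-1-yl (2S)-2-methylbutanoate F4. Ring-closing metathesis between the enone vinyl group and the vinyl carbinol (second-generation Hoveyda–Grubbs catalyst, toluene, 80 °C, 1 mM) forms C1=C2 and gives 26 directly. This route is shorter but less precedented for this ring size, and E/Z control at C1=C2 is uncertain.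

**Step 7 (one-pot silylation and acetal cleavage next to an ester).** The neighbouring ester may participate, or the electron-poor acetal may react sluggishly. The fallback sets out from 12 and comes back at 17. Hydrolysis with Amberlyst-15 in wet acetone lets the free C10 hydroxyl trap the aldehyde as the lactol (3R,5R)-5-ethenyl-2-hydroxy-5-methyloxolan-3-yl (2S)-2-methylbutanoate F5. The lactol reacts through its open form with bromo ylide 16 (Wittig olefination of a lactol, CH2Cl2, rt) to give the hydroxy bromo enoate methyl (2Z,4R,6R)-2-bromo-6-hydroxy-6-methyl-4-{[(2S)-2-methylbutanoyl]oxy}octa-2,7-dienoate F6. Silylation (Et3SiOTf, 2,6-lutidine, CH2Cl2, −78 °C) gives 17.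

## Further compounds

F1 | step 10 | methyl (2E,4R,6R)-2-(hydroxymethyl)-6-methyl-4-{[(2S)-2-methylbutanoyl]oxy}-6-[(triethylsilyl)oxy]octa-2,7-dienoate | COC(=O)/C(CO)=C/[C@H](OC(=O)[C@@H](C)CC)C[C@@](C)(O[Si](CC)(CC)CC)C=C
F2 | step 10 | methyl (2Z,4R,6R)-2-(bromomethyl)-6-methyl-4-{[(2S)-2-methylbutanoyl]oxy}-6-[(triethylsilyl)oxy]octa-2,7-dienoate | COC(=O)/C(CBr)=C/[C@H](OC(=O)[C@@H](C)CC)C[C@@](C)(O[Si](CC)(CC)CC)C=C
F3 | step 10 | methyl (3S,4R,5Z)-4-hydroxy-6-iodo-2-methylidene-3-[(1R,3R)-3-methyl-1-{[(2S)-2-methylbutanoyl]oxy}-3-[(triethylsilyl)oxy]pent-4-en-1-yl]hept-5-enoate | COC(=O)C(=C)[C@@H]([C@@H](O)/C=C(/C)I)[C@H](OC(=O)[C@@H](C)CC)C[C@@](C)(O[Si](CC)(CC)CC)C=C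
F4 | step 12 | (1R,3R)-3-hydroxy-3-methyl-1-[(2S,3R)-4-methylidene-2-[(1Z)-2-methyl-3-oxopenta-1,4-dien-1-yl]-5-oxooxolan-3-yl]pent-4-en-1-yl (2S)-2-methylbutanoate | C=C1C(=O)O[C@@H](/C=C(/C)C(=O)C=C)[C@H]1[C@H](OC(=O)[C@@H](C)CC)C[C@@](C)(O)C=C
F5 | step 7 | (3R,5R)-5-ethenyl-2-hydroxy-5-methyloxolan-3-yl (2S)-2-methylbutanoate (anomers) | C=C[C@@]1(C)C[C@@H](OC(=O)[C@@H](C)CC)C(O)O1
F6 | step 7 | methyl (2Z,4R,6R)-2-bromo-6-hydroxy-6-methyl-4-{[(2S)-2-methylbutanoyl]oxy}octa-2,7-dienoate | COC(=O)/C(Br)=C/[C@H](OC(=O)[C@@H](C)CC)C[C@@](C)(O)C=C
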